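## The problem

Betaethrin A is an achiral diaryl ether. Ring A is a methyl salicylate (C1 bears the ester carbon C7, C2 OH, C4 CH3, C6 the ether oxygen) and ring B a benzyl acetate (C1' ether carbon, C2' OH, C4' OCH3, C6' CH2OAc). With no stereocentre in the target, the whole difficulty is constitutional: the ether oxygen lies between three ortho substituents (the C1 ester, the C2' hydroxyl and the C6' acetoxymethyl group), so joining two finished arenes by a C–O coupling is unattractive. Ring B in addition carries three different oxygen functions whose positions relative to C1' must be fixed without ambiguity. The fragile groups are the benzylic acetate (lost to alkoxide or acidic methanol), the free C2' phenol ortho to the ether oxygen (open to Smiles-type aryl migration in base) and the hindered ester, so the acetate must arrive late and the phenols must be unmasked last under non-basic conditions. Stereocentres may be created in transit only if they are destroyed again; none has to control another. The enabling feature is that C6–O–C1' together with C1–C7 are the atoms of a benzofuran-3(2H)-one, in which C7 is the ketone carbon and C1' the C2 methylene, a carbon acid that can take up two new C–C bonds, to C2' and to C6'. The 1,3-relationship of the C2' and C4' oxygens is that of a vinylogous ester, which two conjugate additions onto an alkoxyethynyl vinyl ketone deliver, and the resulting spiro ketone can return C7 as the methyl ester when it is cleaved with aromatisation of ring B.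

## Retrosynthesis

**Unmasking (27 from 26, 25 and 24).** The last bonds to be cut are the two phenol-protecting O–C bonds of acetate 26, a tert-butyl ether at C2' and a methoxymethyl (MOM) ether at C2, both removable by one acid treatment. The acetate is placed on alcohol 25 while it is the only free hydroxyl, and 25 comes from silyl ether 24. The neighbouring order (global deprotection, then acetylation) would require a primary alcohol to be told apart from two phenols; the chosen order needs no such selectivity. The forward step must use an acid that leaves a benzylic acetate and a methyl ester alone.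

**Aromatising fragmentation (24 from 22).** In diaryl ether 24 the bond between C7 and C1' is reconnected, which leads back to spirodienone 22. In the forward direction an alkoxide attacks ketone C7, the C7–C1' bond breaks, ring B aromatises, C7 becomes the methyl ester and C4' a phenoxide (phenol 23), which is methylated in the same flask. The cut next to it, at the O–C1' or C6–O bond, would mean coupling two hindered arenes. Here the ether bond is never touched, and the C2' and C4' oxygens are distinguished automatically, as a tert-butyl enol ether and a carbonyl oxygen. The forward reaction must attack the benzofuranone ketone and not the vinylogous ester.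

**Oxidation level (22 from 20).** Removing the C5'=C6' double bond gives spirocyclohexenone 20, the direct product of a double conjugate addition. The dehydrogenation has only one place to go, since C5' is the only enolisable carbon of 20.

**Spiroannulation (20 from 7 and 18).** Cutting C1'–C6' and C1'–C2' divides 20 into benzofuranone 7 and the cross-conjugated ynone–enone 18. Against cuts inside either benzene ring (the other roads below), this one forms ring B on a carbon that is already bonded to the ether oxygen and keeps both fragments small: a bicyclic ketone and a six-carbon chain. The forward reaction needs carbon-selective attack of the enolate and a temperature low enough for the tert-butyl alkynyl ether. Two stereocentres appear (C1' and C6') and need no control.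

**Benzofuranone (7 from 6, 3, 1 and 2).** The MOM ether of 7 is removed to give phenol 6. Its C2–C3 bond (C1'–C7 in target numbering, a bond that is made here and broken again later) is cut by a retro-Dieckmann step with the carboxyl lost on the way, giving aryloxyacetate 3. The O–CH2 bond of 3 is cut to the symmetric resorcinol ester 1 and bromoacetate 2. The hindered O–C1' bond is therefore made by the simplest reaction available, a phenoxide alkylation.

**Ynone–enone (18 from 17, 11, 14, 9, 8 and 12).** Ketone 18 comes from carbinol 17 by oxidation. Cutting the bond between the carbinol carbon and the alkyne gives enal 11 and lithium tert-butoxyacetylide 16, which is generated from dichlorovinyl ether 14 and this from trichloroethylene 12. Enal 11 comes from the monosilyl ether 9 of (Z)-butenediol 8. The tert-butyl group is chosen because it is the alkynyl ether substituent that can later be removed from an aryl oxygen by acid without touching the C4' methyl ether.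

## Roads not taken

**Alternative 1:** ring A is built last by an inverse-demand cycloaddition. The cut goes through C1–C2 and C3–C4 of ring A. In the forward direction the aryloxy pyrone A1 is heated with the ketene acetal A2; the bridged lactone aromatises by decarboxylation and loss of one methoxy group to give benzoate A3.
- Merits: ring A arises with complete regiocontrol, the step is thermal and redox-neutral, and no stereocentre is made and destroyed. In these respects it is better than the chosen plan.
- Weak points: A3 carries a methyl ether at C2 that must be cleaved in the presence of the C4' methyl ether, which needs a chelation-directed Lewis-acid demethylation that is awkward beside MOM, silyl and later acetate groups. The fully substituted ring B phenol A4 must be made separately with its own regiochemical problem. A4, a 2,6-disubstituted phenoxide, must then be attached to the pyrone by addition–elimination. The 4-aryloxy donor and the 6-methyl group lower the reactivity of A1 towards A2, so forcing conditions are likely.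
- Comparison: the chosen plan sets against the robust key step of this road that both rings come from simple purchased materials and that the three oxygen functions of ring B are differentiated by construction.

**Alternative 2:** ring B is built by a photochemical Wolff rearrangement and vinylketene–alkyne benzannulation. The cut goes through C2'–C3', C4'–C5' and C1'–C2'. Irradiation of diazo ketone A5 gives a vinylketene that adds methoxyethyne A6 in a (2+2) sense; four-electron ring opening and six-electron electrocyclisation give phenol A7.
- Merits: A7 has the C2' phenol free and the C4' methoxy group in place, so neither a methylation nor a tert-butyl cleavage is needed. After the key step this road is as short as the chosen one or shorter.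
- Weak points: A5 is a β-aryloxy enone carrying a diazo group. Its preparation needs an enol ether formed from the chelated ring A phenol and a diazo transfer, and its alkene geometry bears on the electrocyclisation. A6 is volatile and must be prepared. The free C2' phenol of A7 then has to be told apart from the other hydroxyls during acetylation.
- Comparison: the chosen plan offers a key step with close precedent on benzofuranones and precursors that are easier to reach.

**Alternative 3:** ring A is closed by a vinylogous Dieckmann condensation. The cut is C2–C3 of ring A. A lithium amide base deprotonates a terminal methyl group of dienyl malonate A8, and the trienolate closes onto the cis ester to give salicylate A9 after loss of alkoxide and tautomerisation.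
- Merits: ring A appears directly as the free salicylate, base is the only reagent, and there is no redox adjustment. This is more economical in protecting groups on ring A than the chosen plan.
- Weak points: A8 is a vinylogous carbonate, and amide or liberated alkoxide can displace the aryloxide by addition–elimination. Only one of the two methyl groups leads to cyclisation. The road again rests on phenol A4 and on its attachment to a hindered electrophile.
- Comparison: the chosen plan needs no separate synthesis of a pentasubstituted ring B, and its C–O bond is made by an unhindered alkylation.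

Key step: step 9

## Route

Assumption: the target is achiral and every chiral intermediate is carried as a racemate; compounds 1, 2, 8 and 12 and the common reagents are taken as purchasable.

Step 1
Reactants: 1 methyl 2,6-dihydroxy-4-methylbenzoate; 2 methyl bromoacetate
Product: 3 methyl 2-hydroxy-6-(2-methoxy-2-oxoethoxy)-4-methylbenzoate
Conditions: K2CO3 (1.1 equiv), acetone, 50 °C
Reagents that add atoms: none
Why: Williamson O-alkylation (SN2) of the symmetric resorcinol ester; after one alkylation the remaining hydroxyl is held in a hydrogen bond to the ester carbonyl and is a much poorer nucleophile, so one equivalent of 2 should stop at the monoether.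

Step 2
Reactants: 3 methyl 2-hydroxy-6-(2-methoxy-2-oxoethoxy)-4-methylbenzoate
Product: 6 4-hydroxy-6-methylbenzofuran-3(2H)-one, via methyl 3,4-dihydroxy-6-methylbenzofuran-2-carboxylate 4 (not isolated), via 3,4-dihydroxy-6-methylbenzofuran-2-carboxylic acid 5 (not isolated)
Conditions: KOt-Bu (2.5 equiv), THF, 0 °C → rt; then 6 M aq HCl, reflux
Reagents that add atoms: none
Why: Dieckmann condensation, the aryloxyacetate enolate closing the five-membered ring onto the neighbouring benzoate ester (5-exo-trig) with the product held as its enolate; hot aqueous acid then hydrolyses the enolised β-keto ester and the β-keto acid decarboxylates to the benzofuranone.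

Step 3
Reactants: 6 4-hydroxy-6-methylbenzofuran-3(2H)-one
Product: 7 4-(methoxymethoxy)-6-methylbenzofuran-3(2H)-one
Conditions: MOMCl, i-Pr2NEt, CH2Cl2, 0 °C → rt
Reagents that add atoms: chloromethyl methyl ether, COCCl
Why: O-alkylation of the phenol with an α-chloro ether under a weak amine base that leaves the C2 methylene alone; the MOM ether keeps the phenol from consuming the catalytic base of step 9.

Step 4
Reactants: 8 (Z)-but-2-ene-1,4-diol
Product: 9 (Z)-4-(tert-butyldimethylsilyloxy)but-2-en-1-ol
Conditions: NaH (1.0 equiv), THF, 0 °C; then TBSCl (1.0 equiv)
Reagents that add atoms: tert-butyldimethylsilyl chloride, CC(C)(C)[Si](C)(C)Cl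
Why: Monosilylation of a symmetric diol through its sparingly soluble monosodium alkoxide, which is silylated before a second deprotonation can take place.

Step 5
Reactants: 9 (Z)-4-(tert-butyldimethylsilyloxy)but-2-en-1-ol
Product: 11 (E)-4-(tert-butyldimethylsilyloxy)but-2-enal, via (Z)-4-(tert-butyldimethylsilyloxy)but-2-enal 10 (not isolated)
Conditions: pyridinium chlorochromate [C5H5NH][CrO3Cl], CH2Cl2, rt
Reagents that add atoms: none
Why: Chlorochromate oxidation of the allylic alcohol; the mildly acidic reagent isomerises the first-formed (Z)-enal to the thermodynamically preferred (E)-enal, which sets the alkene geometry of 18.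

Step 6
Reactants: 12 trichloroethylene
Product: 14 tert-butyl (E)-1,2-dichlorovinyl ether, via dichloroacetylene 13 (not isolated)
Conditions: KOt-Bu (1.1 equiv), THF, −50 °C → rt
Reagents that add atoms: potassium tert-butoxide, CC(C)(C)[O-].[K+]
Why: The alkoxide dehydrochlorinates trichloroethylene and then adds to the transient dichloroacetylene in anti fashion, the established entry to 1,2-dichlorovinyl ethers as precursors of alkynyl ethers; the haloalkyne is consumed as it forms.

Step 7
Reactants: 14 tert-butyl (E)-1,2-dichlorovinyl ether; 11 (E)-4-(tert-butyldimethylsilyloxy)but-2-enal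
Product: 17 racemic (E)-1-tert-butoxy-6-(tert-butyldimethylsilyloxy)hex-4-en-1-yn-3-ol, via tert-butyl chloroethynyl ether 15 (not isolated), via lithium tert-butoxyacetylide 16 (not isolated)
Conditions: n-BuLi (2.1 equiv), THF, −78 → −40 °C; then 11, −78 °C; aq NaH2PO4/Na2HPO4 buffer (pH 7)
Reagents that add atoms: none
Why: Butyllithium effects dehydrochlorination to the chloroalkyne and then chlorine–lithium exchange, the standard generation of lithium alkoxyacetylides, and the acetylide adds 1,2 to the unhindered enal; the carbinol centre is formed racemic and is removed in step 8.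

Step 8
Reactants: 17 racemic (E)-1-tert-butoxy-6-(tert-butyldimethylsilyloxy)hex-4-en-1-yn-3-ol
Product: 18 (E)-1-tert-butoxy-6-(tert-butyldimethylsilyloxy)hex-4-en-1-yn-3-one
Conditions: MnO2 (activated, excess), CH2Cl2, 0 °C → rt
Reagents that add atoms: none
Why: MnO2 oxidises an alcohol that is both allylic and propargylic under neutral conditions, which spares the acid- and heat-sensitive alkynyl ether and the silyl ether.

Step 9
Reactants: 7 4-(methoxymethoxy)-6-methylbenzofuran-3(2H)-one; 18 (E)-1-tert-butoxy-6-(tert-butyldimethylsilyloxy)hex-4-en-1-yn-3-one
Product: 20 racemic 2'-tert-butoxy-6'-[(tert-butyldimethylsilyloxy)methyl]-4-(methoxymethoxy)-6-methyl-3H-spiro[benzofuran-2,1'-cyclohex-2'-ene]-3,4'-dione (mixture of two diastereomers), via open-chain mono-Michael adduct 19 (not isolated)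
Conditions: KOt-Bu (0.15 equiv), THF/t-BuOH, 0 °C → rt, slow addition of 18
Reagents that add atoms: none
Why: Catalytic tert-butoxide converts 7 into its enolate (the C2 methylene is its only acidic site); the soft carbon terminus adds to the alkene carbon of 18 that bears the silyloxymethyl group (bond C1'–C6'), and proton transfer gives adduct 19 and returns the base. Adduct 19 still has one C2 hydrogen, so the enolate re-forms at the same carbon and attacks the tert-butoxy-bearing alkyne carbon (bond C1'–C2') in a 6-endo-dig closure; protonation of the allenolate gives the vinylogous ester of 20. The closest known reaction type is the base-catalysed double conjugate addition of benzofuran-3(2H)-ones to alkoxyethynyl vinyl ketones that gives grisan spirocyclohexenones, from which this case differs only in the spectator alkoxy group. The constitution is fixed by the substrates: both bonds can form only at C2 of 7, and whichever terminus of 18 reacts first the same spirocycle results, the alkene being expected to react first because the alkoxy group donates into the ynone. The two new stereocentres (spiro C1' and C6') are not controlled; a mixture of racemic diastereomers is expected and accepted, because C6' becomes trigonal in step 10 and C1' in step 11. The selectivities needed are carbon over oxygen attack of the enolate, which the soft doubly stabilised nucleophile and the reversibility of oxygen addition favour, and ring closure over addition to a second molecule of 18, which slow addition of 18 and the six-membered intramolecular transition state favour. The temperature is kept at or below ambient because tert-butyl alkynyl ethers lose 2-methylpropene on heating.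

Step 10
Reactants: 20 racemic 2'-tert-butoxy-6'-[(tert-butyldimethylsilyloxy)methyl]-4-(methoxymethoxy)-6-methyl-3H-spiro[benzofuran-2,1'-cyclohex-2'-ene]-3,4'-dione (mixture of two diastereomers)
Product: 22 racemic 2'-tert-butoxy-6'-[(tert-butyldimethylsilyloxy)methyl]-4-(methoxymethoxy)-6-methyl-3H-spiro[benzofuran-2,1'-cyclohexa-2',5'-diene]-3,4'-dione, via trimethylsilyl dienol ether 21 (not isolated)
Conditions: LiN(i-Pr)2, Me3SiCl (in situ), THF, −78 °C; then Pd(OAc)2 (1.1 equiv), MeCN, rt
Reagents that add atoms: none
Why: Saegusa–Ito oxidation: C5' is the only enolisable carbon (C1' is quaternary and the benzofuranone ketone has no α-hydrogen), so kinetic deprotonation with in-situ silylation gives a single silyl dienol ether, which divalent palladium converts into the cross-conjugated dienone through a palladium enolate and β-hydride elimination of the C6' hydrogen. Both diastereomers of 20 converge, since the C6' stereocentre disappears.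

Step 11
Reactants: 22 racemic 2'-tert-butoxy-6'-[(tert-butyldimethylsilyloxy)methyl]-4-(methoxymethoxy)-6-methyl-3H-spiro[benzofuran-2,1'-cyclohexa-2',5'-diene]-3,4'-dione
Product: 24 methyl 2-{2-tert-butoxy-6-[(tert-butyldimethylsilyloxy)methyl]-4-methoxyphenoxy}-6-(methoxymethoxy)-4-methylbenzoate, via diaryl ether phenol 23 (not isolated)
Conditions: NaOMe (1.2 equiv), MeOH/THF, 0 °C; then MeI (5 equiv), DMF, rt
Reagents that add atoms: sodium methoxide, C[O-].[Na+]; iodomethane, CI
Why: Methoxide adds to the strained, α-oxygenated benzofuranone ketone and the adduct fragments (retro-Claisen) because the departing carbon C1' is the para position of a phenoxide, so ring B aromatises; this is the known alkoxide opening of grisadienones to diaryl ethers. The C4' phenoxide is then O-methylated in the same flask (Williamson), and the last stereocentre disappears.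

Step 12
Reactants: 24 methyl 2-{2-tert-butoxy-6-[(tert-butyldimethylsilyloxy)methyl]-4-methoxyphenoxy}-6-(methoxymethoxy)-4-methylbenzoate
Product: 25 methyl 2-[2-tert-butoxy-6-(hydroxymethyl)-4-methoxyphenoxy]-6-(methoxymethoxy)-4-methylbenzoate
Conditions: HF·pyridine, pyridine, THF, 0 °C → rt
Reagents that add atoms: none
Why: Fluoride cleavage of the primary silyl ether under buffered, non-basic conditions that leave the MOM and tert-butyl aryl ethers untouched and generate no alkoxide that could attack the ester.

Step 13
Reactants: 25 methyl 2-[2-tert-butoxy-6-(hydroxymethyl)-4-methoxyphenoxy]-6-(methoxymethoxy)-4-methylbenzoate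
Product: 26 methyl 2-[2-(acetoxymethyl)-6-tert-butoxy-4-methoxyphenoxy]-6-(methoxymethoxy)-4-methylbenzoate
Conditions: Ac2O, pyridine, 4-(dimethylamino)pyridine (cat.), CH2Cl2, 0 °C
Reagents that add atoms: acetic anhydride, CC(=O)OC(C)=O
Why: Nucleophile-catalysed acylation of the only free hydroxyl group in the molecule, so no chemoselectivity is asked for.

Step 14
Reactants: 26 methyl 2-[2-(acetoxymethyl)-6-tert-butoxy-4-methoxyphenoxy]-6-(methoxymethoxy)-4-methylbenzoate
Product: 27 betaethrin A, methyl 2-[2-(acetoxymethyl)-6-hydroxy-4-methoxyphenoxy]-6-hydroxy-4-methylbenzoate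
Conditions: CF3CO2H/CH2Cl2 (1:4), H2O (5 equiv), 0 °C → rt, 0.01 M; then aq NaHCO3
Reagents that add atoms: none
Why: Acidolysis: the aryl tert-butyl ether gives the phenol and 2-methylpropene and the MOM acetal gives the phenol, formaldehyde and methanol. The benzylic acetate should survive cold non-nucleophilic acid, because its only ortho donor is the weakly donating diaryl ether oxygen and the two meta oxygens destabilise a benzylic cation; the methyl ester is likewise stable.

## Compound list

1 | methyl 2,6-dihydroxy-4-methylbenzoate | COC(=O)c1c(O)cc(C)cc1O | starting material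
2 | methyl bromoacetate | COC(=O)CBr | starting material
3 | methyl 2-hydroxy-6-(2-methoxy-2-oxoethoxy)-4-methylbenzoate | COC(=O)COc1cc(C)cc(O)c1C(=O)OC | intermediate
4 | methyl 3,4-dihydroxy-6-methylbenzofuran-2-carboxylate (enol form of the Dieckmann product, not isolated) | COC(=O)c1oc2cc(C)cc(O)c2c1O | intermediate
5 | 3,4-dihydroxy-6-methylbenzofuran-2-carboxylic acid (not isolated) | OC(=O)c1oc2cc(C)cc(O)c2c1O | intermediate
6 | 4-hydroxy-6-methylbenzofuran-3(2H)-one | Cc1cc(O)c2C(=O)COc2c1 | intermediate
7 | 4-(methoxymethoxy)-6-methylbenzofuran-3(2H)-one | Cc1cc(OCOC)c2C(=O)COc2c1 | intermediate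
8 | (Z)-but-2-ene-1,4-diol | OC/C=C\CO | starting material
9 | (Z)-4-(tert-butyldimethylsilyloxy)but-2-en-1-ol | OC/C=C\CO[Si](C)(C)C(C)(C)C | intermediate
10 | (Z)-4-(tert-butyldimethylsilyloxy)but-2-enal (not isolated) | O=C/C=C\CO[Si](C)(C)C(C)(C)C | intermediate
11 | (E)-4-(tert-butyldimethylsilyloxy)but-2-enal | O=C/C=C/CO[Si](C)(C)C(C)(C)C | intermediate
12 | trichloroethylene | ClC=C(Cl)Cl | starting material
13 | dichloroacetylene (not isolated) | ClC#CCl | intermediate
14 | tert-butyl (E)-1,2-dichlorovinyl ether | Cl/C=C(/Cl)OC(C)(C)C | intermediate
15 | tert-butyl chloroethynyl ether (not isolated) | CC(C)(C)OC#CCl | intermediate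
16 | lithium tert-butoxyacetylide (not isolated) | CC(C)(C)OC#C[Li] | intermediate
17 | racemic (E)-1-tert-butoxy-6-(tert-butyldimethylsilyloxy)hex-4-en-1-yn-3-ol | CC(C)(C)OC#CC(O)/C=C/CO[Si](C)(C)C(C)(C)C | intermediate
18 | (E)-1-tert-butoxy-6-(tert-butyldimethylsilyloxy)hex-4-en-1-yn-3-one | CC(C)(C)OC#CC(=O)/C=C/CO[Si](C)(C)C(C)(C)C | intermediate
19 | 2-[6-tert-butoxy-1-(tert-butyldimethylsilyloxy)-4-oxohex-5-yn-2-yl]-4-(methoxymethoxy)-6-methylbenzofuran-3(2H)-one (racemic, mixture of diastereomers, not isolated) | Cc1cc(OCOC)c2C(=O)C(Oc2c1)C(CO[Si](C)(C)C(C)(C)C)CC(=O)C#COC(C)(C)C | intermediate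
20 | racemic 2'-tert-butoxy-6'-[(tert-butyldimethylsilyloxy)methyl]-4-(methoxymethoxy)-6-methyl-3H-spiro[benzofuran-2,1'-cyclohex-2'-ene]-3,4'-dione (mixture of two diastereomers) | Cc1cc(OCOC)c2C(=O)C3(Oc2c1)C(OC(C)(C)C)=CC(=O)CC3CO[Si](C)(C)C(C)(C)C | intermediate
21 | racemic 2'-tert-butoxy-6'-[(tert-butyldimethylsilyloxy)methyl]-4-(methoxymethoxy)-6-methyl-4'-(trimethylsilyloxy)-3H-spiro[benzofuran-2,1'-cyclohexa-2',4'-dien]-3-one (mixture of diastereomers, not isolated) | Cc1cc(OCOC)c2C(=O)C3(Oc2c1)C(OC(C)(C)C)=CC(O[Si](C)(C)C)=CC3CO[Si](C)(C)C(C)(C)C | intermediate
22 | racemic 2'-tert-butoxy-6'-[(tert-butyldimethylsilyloxy)methyl]-4-(methoxymethoxy)-6-methyl-3H-spiro[benzofuran-2,1'-cyclohexa-2',5'-diene]-3,4'-dione | Cc1cc(OCOC)c2C(=O)C3(Oc2c1)C(OC(C)(C)C)=CC(=O)C=C3CO[Si](C)(C)C(C)(C)C | intermediate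
23 | methyl 2-{2-tert-butoxy-6-[(tert-butyldimethylsilyloxy)methyl]-4-hydroxyphenoxy}-6-(methoxymethoxy)-4-methylbenzoate (present as its sodium phenoxide, not isolated) | COC(=O)c1c(OCOC)cc(C)cc1Oc1c(OC(C)(C)C)cc(O)cc1CO[Si](C)(C)C(C)(C)C | intermediate
24 | methyl 2-{2-tert-butoxy-6-[(tert-butyldimethylsilyloxy)methyl]-4-methoxyphenoxy}-6-(methoxymethoxy)-4-methylbenzoate | COC(=O)c1c(OCOC)cc(C)cc1Oc1c(OC(C)(C)C)cc(OC)cc1CO[Si](C)(C)C(C)(C)C | intermediate
25 | methyl 2-[2-tert-butoxy-6-(hydroxymethyl)-4-methoxyphenoxy]-6-(methoxymethoxy)-4-methylbenzoate | COC(=O)c1c(OCOC)cc(C)cc1Oc1c(OC(C)(C)C)cc(OC)cc1CO | intermediate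
26 | methyl 2-[2-(acetoxymethyl)-6-tert-butoxy-4-methoxyphenoxy]-6-(methoxymethoxy)-4-methylbenzoate | COC(=O)c1c(OCOC)cc(C)cc1Oc1c(OC(C)(C)C)cc(OC)cc1COC(C)=O | intermediate
27 | betaethrin A, methyl 2-[2-(acetoxymethyl)-6-hydroxy-4-methoxyphenoxy]-6-hydroxy-4-methylbenzoate | COC(=O)c1c(O)cc(C)cc1Oc1c(O)cc(OC)cc1COC(C)=O | target

## Step count and risks

Total step count: 14. Longest linear sequence: 10 steps (steps 4, 5, 7, 8, 9, 10, 11, 12, 13 and 14, from diol 8). The benzofuranone branch (steps 1 to 3) and the dichlorovinyl ether (step 6) converge on it.

**Step 9 (key step).**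
- Most likely failure: side reactions of 18 under alkoxide outrun the productive additions. A 1,3-proton shift can deconjugate the γ-silyloxy enone into its silyl dienol ether isomer. The enolate of 19 can also add to a second molecule of 18, because ring closure has to create a quaternary centre next to the bulky tert-butoxy group.
- Fallback: raise the acceptor to the alkyne oxidation level; the same two bonds are then formed at the same carbon. It sets out from 7 and 14. Purchased tert-butyldimethyl(prop-2-yn-1-yloxy)silane F1 would be lithiated with n-BuLi and formylated with dimethylformamide to 4-(tert-butyldimethylsilyloxy)but-2-ynal F2. Addition of acetylide 16, generated from 14 as in step 7, would give racemic 1-tert-butoxy-6-(tert-butyldimethylsilyloxy)hexa-1,4-diyn-3-ol F3, and MnO2 would give 1-tert-butoxy-6-(tert-butyldimethylsilyloxy)hexa-1,4-diyn-3-one F4. Double conjugate addition of 7 to F4 under the conditions of step 9 has no isomerisable enone and an unhindered first acceptor carbon. It would lead directly to dienone 22, where the route is rejoined and step 10 becomes unnecessary.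

**Step 7.**
- Most likely failure: acid-triggered rearrangement of the alkoxyalkynyl carbinol 17 (Meyer–Schuster-type conversion into a dienoate ester) during work-up or chromatography, because the electron-rich alkyne is protonated very easily.
- Fallback: avoid the carbinol. Setting out from 11, chlorite oxidation (NaClO2, NaH2PO4, 2-methylbut-2-ene) would give (E)-4-(tert-butyldimethylsilyloxy)but-2-enoic acid F5. Carbodiimide coupling with N,O-dimethylhydroxylamine would give (E)-4-(tert-butyldimethylsilyloxy)-N-methoxy-N-methylbut-2-enamide F6. Acylation of acetylide 16 with F6 would give ynone 18 directly, where the route is rejoined without step 8.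

**Step 10.**
- Most likely failure: return of 21 to 20 by protodesilylation (acetic acid is liberated in the palladium stage), combined with slow β-hydride elimination at the C6' hydrogen beside the quaternary centre.
- Fallback: a selenoxide syn-elimination, which is intramolecular and less sensitive to hindrance. Setting out from 20, the lithium enolate would be trapped with PhSeCl, anti to the silyloxymethyl group and therefore cis to the C6' hydrogen, to give racemic 2'-tert-butoxy-6'-[(tert-butyldimethylsilyloxy)methyl]-4-(methoxymethoxy)-6-methyl-5'-(phenylselanyl)-3H-spiro[benzofuran-2,1'-cyclohex-2'-ene]-3,4'-dione F7. Oxidation with H2O2 in the presence of pyridine would give 22, where the route is rejoined. The fallback of step 9 bypasses this step altogether.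

**Step 11.**
- Most likely failure: slow attack of methoxide on the ketone, which is shielded by the peri MOM ether and the quaternary carbon. Reversible conjugate additions to the dienone then gain time, and they can end in exchange of the tert-butoxy group. In the second stage, O-methylation in the protic medium may be sluggish.
- Fallback: use the smaller hydroxide and make both methyl groups by alkylation. Setting out from 22, LiOH in aqueous THF at 0 °C would give 2-{2-tert-butoxy-6-[(tert-butyldimethylsilyloxy)methyl]-4-hydroxyphenoxy}-6-(methoxymethoxy)-4-methylbenzoic acid F8. K2CO3 and MeI in DMF would convert its carboxylate and phenoxide together into 24, where the route is rejoined.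

**Step 14.**
- Most likely failure: Friedel–Crafts capture of the tert-butyl and methoxymethyl cations by the electron-rich ring B (C3' and C5' are activated), or ionisation of the benzylic acetate.
- Fallback: remove the protecting groups before the acetate exists, in a solvent that traps the cations. Setting out from 24, HCl in methanol would cleave the silyl, MOM and tert-butyl ethers to methyl 2-hydroxy-6-[2-hydroxy-6-(hydroxymethyl)-4-methoxyphenoxy]-4-methylbenzoate F9. Acetyl chloride with 2,4,6-collidine at −78 °C, conditions under which a primary alcohol reacts much faster than un-ionised phenols, would then give 27 directly.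

Further compounds
F1 | step 9 | tert-butyldimethyl(prop-2-yn-1-yloxy)silane | C#CCO[Si](C)(C)C(C)(C)C
F2 | step 9 | 4-(tert-butyldimethylsilyloxy)but-2-ynal | O=CC#CCO[Si](C)(C)C(C)(C)C
F3 | step 9 | racemic 1-tert-butoxy-6-(tert-butyldimethylsilyloxy)hexa-1,4-diyn-3-ol | CC(C)(C)OC#CC(O)C#CCO[Si](C)(C)C(C)(C)C
F4 | step 9 | 1-tert-butoxy-6-(tert-butyldimethylsilyloxy)hexa-1,4-diyn-3-one | CC(C)(C)OC#CC(=O)C#CCO[Si](C)(C)C(C)(C)C
F5 | step 7 | (E)-4-(tert-butyldimethylsilyloxy)but-2-enoic acid | OC(=O)/C=C/CO[Si](C)(C)C(C)(C)C
F6 | step 7 | (E)-4-(tert-butyldimethylsilyloxy)-N-methoxy-N-methylbut-2-enamide | CON(C)C(=O)/C=C/CO[Si](C)(C)C(C)(C)C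
F7 | step 10 | racemic 2'-tert-butoxy-6'-[(tert-butyldimethylsilyloxy)methyl]-4-(methoxymethoxy)-6-methyl-5'-(phenylselanyl)-3H-spiro[benzofuran-2,1'-cyclohex-2'-ene]-3,4'-dione (mixture of diastereomers) | Cc1cc(OCOC)c2C(=O)C3(Oc2c1)C(OC(C)(C)C)=CC(=O)C([Se]c4ccccc4)C3CO[Si](C)(C)C(C)(C)C
F8 | step 11 | 2-{2-tert-butoxy-6-[(tert-butyldimethylsilyloxy)methyl]-4-hydroxyphenoxy}-6-(methoxymethoxy)-4-methylbenzoic acid | OC(=O)c1c(OCOC)cc(C)cc1Oc1c(OC(C)(C)C)cc(O)cc1CO[Si](C)(C)C(C)(C)C
F9 | step 14 | methyl 2-hydroxy-6-[2-hydroxy-6-(hydroxymethyl)-4-methoxyphenoxy]-4-methylbenzoate | COC(=O)c1c(O)cc(C)cc1Oc1c(O)cc(OC)cc1CO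
A1 | alternative 1 | methyl 4-{2-[(tert-butyldimethylsilyloxy)methyl]-4-methoxy-6-(methoxymethoxy)phenoxy}-6-methyl-2-oxo-2H-pyran-3-carboxylate | COC(=O)C1=C(Oc2c(OCOC)cc(OC)cc2CO[Si](C)(C)C(C)(C)C)C=C(C)OC1=O
A2 | alternative 1 | 1,1-dimethoxyethene | C=C(OC)OC
A3 | alternative 1 | methyl 2-{2-[(tert-butyldimethylsilyloxy)methyl]-4-methoxy-6-(methoxymethoxy)phenoxy}-6-methoxy-4-methylbenzoate | COC(=O)c1c(OC)cc(C)cc1Oc1c(OCOC)cc(OC)cc1CO[Si](C)(C)C(C)(C)C
A4 | alternative 1 | 2-[(tert-butyldimethylsilyloxy)methyl]-4-methoxy-6-(methoxymethoxy)phenol | Oc1c(OCOC)cc(OC)cc1CO[Si](C)(C)C(C)(C)C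
A5 | alternative 2 | methyl 2-({2-[(tert-butyldimethylsilyloxy)methyl]-4-diazo-3-oxobut-1-en-1-yl}oxy)-6-(methoxymethoxy)-4-methylbenzoate (alkene geometry left open) | COC(=O)c1c(OCOC)cc(C)cc1OC=C(CO[Si](C)(C)C(C)(C)C)C(=O)C=[N+]=[N-]
A6 | alternative 2 | methoxyethyne | COC#C
A7 | alternative 2 | methyl 2-{2-[(tert-butyldimethylsilyloxy)methyl]-6-hydroxy-4-methoxyphenoxy}-6-(methoxymethoxy)-4-methylbenzoate | COC(=O)c1c(OCOC)cc(C)cc1Oc1c(O)cc(OC)cc1CO[Si](C)(C)C(C)(C)C
A8 | alternative 3 | dimethyl 2-(1-{2-[(tert-butyldimethylsilyloxy)methyl]-4-methoxy-6-(methoxymethoxy)phenoxy}-3-methylbut-2-en-1-ylidene)malonate | COC(=O)C(C(=O)OC)=C(Oc1c(OCOC)cc(OC)cc1CO[Si](C)(C)C(C)(C)C)C=C(C)C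
A9 | alternative 3 | methyl 2-{2-[(tert-butyldimethylsilyloxy)methyl]-4-methoxy-6-(methoxymethoxy)phenoxy}-6-hydroxy-4-methylbenzoate | COC(=O)c1c(O)cc(C)cc1Oc1c(OCOC)cc(OC)cc1CO[Si](C)(C)C(C)(C)C
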